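**Assumptions:** Germacrane numbering is used as locants in names (C12 = lactone C=O, C13 = CH2OH, C14/C15 = methyls on C10/C4). Only substrates and building blocks that supply skeletal carbon are numbered; other reagents appear under Conditions. The route is a paper design and has not been run.

## Retrosynthetic overview

1. Target 40 ⇐ 13-O-TBDPS ether 39 ⇐ macrocyclic enone 38 (CBS reduction) ⇐ intramolecular Nozaki–Hiyama–Kishi closure of C1–C10 in iodo-aldehyde 36 (10-membered ring, formed last).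
2. Butenolide (second ring) ⇐ intramolecular HWE of a C6-O-phosphonoacetate (carrying C11–C13) onto a C7 ketone.
3. 4,5-Epoxide (first ring) ⇐ C6-OH-directed, A(1,3)-controlled peracid epoxidation; C5–C6 ⇐ chelation-controlled addition of an (E)-alkenyl Grignard (from 4-pentyn-1-ol) to an α-OPMB aldehyde.
4. C8 carbinol and (Z)-vinyl iodide ⇐ chelation-controlled propynyl addition, then Red-Al/I2; C6–C7–C8 is glycerol, whose C2 (= C7) relays chirality and is later oxidised to the ketone.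
5. First stereocentre ⇐ lipase-catalysed desymmetrising acetylation of achiral 2-O-PMB-glycerol.

## Route

Step 1
Reactants: 1 cis-1,3-O-benzylideneglycerol (cis-2-phenyl-1,3-dioxan-5-ol)
Product: 2 cis-5-[(4-methoxybenzyl)oxy]-2-phenyl-1,3-dioxane
Conditions: NaH, PMBCl, Bu4NI (cat.), DMF, 0 °C → rt
Reagents that add atoms: 4-methoxybenzyl chloride COc1ccc(CCl)cc1
Why: Williamson etherification of the only free hydroxyl; no stereocentre is involved (1 and 2 are achiral).

Step 2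
Reactants: 2 cis-5-[(4-methoxybenzyl)oxy]-2-phenyl-1,3-dioxane
Product: 3 2-[(4-methoxybenzyl)oxy]propane-1,3-diol
Conditions: AcOH/H2O 4:1, 45 °C
Reagents that add atoms: none
Why: Mild acetal hydrolysis removes the benzylidene group while the PMB ether survives, giving the prochiral diol.

Step 3
Reactants: 3 2-[(4-methoxybenzyl)oxy]propane-1,3-diol
Product: 4 (S)-3-hydroxy-2-[(4-methoxybenzyl)oxy]propyl acetate
Conditions: lipase (Burkholderia cepacia lipase, Amano PS, immobilised), vinyl acetate, MTBE, 25 °C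
Reagents that add atoms: vinyl acetate CC(=O)OC=C
Why: Lipase-catalysed enantiotopic-group-selective transesterification (desymmetrisation) acetylates one CH2OH arm and sets the first stereocentre (C7); ≥95% ee is expected by analogy with 2-O-benzylglycerol, and acetaldehyde release makes it irreversible.

Step 4
Reactants: 4 (S)-3-hydroxy-2-[(4-methoxybenzyl)oxy]propyl acetate
Product: 5 (R)-3-[(tert-butyldiphenylsilyl)oxy]-2-[(4-methoxybenzyl)oxy]propyl acetate
Conditions: TBDPSCl, imidazole, CH2Cl2, 0 °C → rt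
Reagents that add atoms: tert-butyl(chloro)diphenylsilane CC(C)(C)[Si](Cl)(c1ccccc1)c1ccccc1
Why: Silylation of the free primary alcohol (future C6 arm) is fast at 0 °C, so acetyl migration does not erode ee; the descriptor change is CIP-only.

Step 5
Reactants: 5 (R)-3-[(tert-butyldiphenylsilyl)oxy]-2-[(4-methoxybenzyl)oxy]propyl acetate
Product: 6 (R)-3-[(tert-butyldiphenylsilyl)oxy]-2-[(4-methoxybenzyl)oxy]propan-1-ol
Conditions: K2CO3 (0.2 equiv), MeOH, 0 °C
Reagents that add atoms: none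
Why: Zemplén-type methanolysis frees the future C8 arm; the TBDPS ether does not migrate under these conditions.

Step 6
Reactants: 6 (R)-3-[(tert-butyldiphenylsilyl)oxy]-2-[(4-methoxybenzyl)oxy]propan-1-ol
Product: 7 (S)-3-[(tert-butyldiphenylsilyl)oxy]-2-[(4-methoxybenzyl)oxy]propanal
Conditions: Dess–Martin periodinane, NaHCO3, CH2Cl2, 0 °C → rt; used crude
Reagents that add atoms: none
Why: Buffered Dess–Martin oxidation gives the α-alkoxy aldehyde without epimerisation.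

Step 7
Reactants: 7 (S)-3-[(tert-butyldiphenylsilyl)oxy]-2-[(4-methoxybenzyl)oxy]propanal; 8 1-propynylmagnesium bromide
Product: 9 (2S,3S)-1-[(tert-butyldiphenylsilyl)oxy]-2-[(4-methoxybenzyl)oxy]hex-4-yn-3-ol
Conditions: MgBr2·OEt2, CH2Cl2, −78 °C; then 8 (0.5 M in THF); aq NH4Cl; minor anti epimer removed by chromatography
Reagents that add atoms: 1-propynylmagnesium bromide CC#C[Mg]Br
Why: Cram-chelate-controlled Grignard addition (Mg bridging C=O and the α-OPMB oxygen) delivers the alkyne anti to the C6 arm, giving the 7,8-syn alcohol and thus the C8 configuration of the target.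

Step 8
Reactants: 9 (2S,3S)-1-[(tert-butyldiphenylsilyl)oxy]-2-[(4-methoxybenzyl)oxy]hex-4-yn-3-ol
Product: 11 (2S,3S,4Z)-1-[(tert-butyldiphenylsilyl)oxy]-5-iodo-2-[(4-methoxybenzyl)oxy]hex-4-en-3-ol, via cyclic sodium alkenylalanate 10 (not isolated)
Conditions: Red-Al, THF, 0 °C → rt; then I2, THF, −78 → 0 °C; aq Na/K tartrate
Reagents that add atoms: iodine II
Why: Alkoxide-directed trans-hydroalumination of the propargylic alcohol puts Al on the distal carbon (C10) cis to C8, and iodinolysis with retention gives the (Z)-vinyl iodide.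

Step 9
Reactants: 11 (2S,3S,4Z)-1-[(tert-butyldiphenylsilyl)oxy]-5-iodo-2-[(4-methoxybenzyl)oxy]hex-4-en-3-ol; 12 tiglic acid
Product: 13 (2S,3S,4Z)-1-[(tert-butyldiphenylsilyl)oxy]-5-iodo-2-[(4-methoxybenzyl)oxy]hex-4-en-3-yl (2E)-2-methylbut-2-enoate
Conditions: DCC, DMAP (0.3 equiv), CH2Cl2, 0 °C → rt
Reagents that add atoms: tiglic acid C/C=C(\C)C(=O)O
Why: Steglich esterification installs the C8 tiglate early (avoiding a late free C8-OH, which could translactonise) and avoids the vinylketene deconjugation seen with the acid chloride and amine base.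

Step 10
Reactants: 13 (2S,3S,4Z)-1-[(tert-butyldiphenylsilyl)oxy]-5-iodo-2-[(4-methoxybenzyl)oxy]hex-4-en-3-yl (2E)-2-methylbut-2-enoate
Product: 14 (2S,3S,4Z)-1-hydroxy-5-iodo-2-[(4-methoxybenzyl)oxy]hex-4-en-3-yl (2E)-2-methylbut-2-enoate
Conditions: TBAF/AcOH 1:1, THF, 0 °C → rt
Reagents that add atoms: none
Why: Acetic-acid-buffered fluoride desilylation frees the C6 arm without base-induced 1,3-migration of the tiglate.

Step 11
Reactants: 14 (2S,3S,4Z)-1-hydroxy-5-iodo-2-[(4-methoxybenzyl)oxy]hex-4-en-3-yl (2E)-2-methylbut-2-enoate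
Product: 15 (2R,3S,4Z)-5-iodo-2-[(4-methoxybenzyl)oxy]-1-oxohex-4-en-3-yl (2E)-2-methylbut-2-enoate
Conditions: Dess–Martin periodinane, NaHCO3, CH2Cl2, 0 °C; used at once
Reagents that add atoms: none
Why: Neutral Dess–Martin oxidation gives the β-acyloxy-α-alkoxy aldehyde without β-elimination or epimerisation (descriptor change at C7 is CIP-only).

Step 12
Reactants: 16 4-pentyn-1-ol; 17 trimethylaluminium
Product: 19 (E)-5-iodo-4-methylpent-4-en-1-ol, via (E)-alkenylalane 18 (not isolated)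
Conditions: 17 (3 equiv), Cp2ZrCl2 (0.25 equiv), CH2Cl2, 0 °C → rt; then I2, THF, −30 → 0 °C; aq Na/K tartrate
Reagents that add atoms: trimethylaluminium C[Al](C)C; iodine II
Why: Negishi Zr-catalysed syn-carboalumination adds Me (future C15) and Al across the terminal alkyne regioselectively, and iodinolysis with retention gives the (E)-trisubstituted vinyl iodide.

Step 13
Reactants: 19 (E)-5-iodo-4-methylpent-4-en-1-ol
Product: 20 (E)-tert-butyl[(5-iodo-4-methylpent-4-en-1-yl)oxy]dimethylsilane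
Conditions: TBSCl, imidazole, DMF, rt
Reagents that add atoms: tert-butyl(chloro)dimethylsilane CC(C)(C)[Si](C)(C)Cl
Why: Standard silyl protection of the future C1 hydroxyl.

Step 14
Reactants: 20 (E)-tert-butyl[(5-iodo-4-methylpent-4-en-1-yl)oxy]dimethylsilane; 15 (2R,3S,4Z)-5-iodo-2-[(4-methoxybenzyl)oxy]-1-oxohex-4-en-3-yl (2E)-2-methylbut-2-enoate
Product: 23 (2Z,4S,5S,6R,7E)-11-[(tert-butyldimethylsilyl)oxy]-6-hydroxy-2-iodo-5-[(4-methoxybenzyl)oxy]-8-methylundeca-2,7-dien-4-yl (2E)-2-methylbut-2-enoate, via alkenyllithium 21 (not isolated), via alkenylmagnesium bromide 22 (not isolated)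
Conditions: 20 (1.3 equiv), t-BuLi (2.0 equiv per 20), Et2O, −78 °C; MgBr2·OEt2, −78 → −20 °C; then 15, CH2Cl2, −78 °C; cold aq NH4Cl
Reagents that add atoms: alkenylmagnesium bromide 22 CC(C)(C)[Si](C)(C)OCCC/C(C)=C/[Mg]Br
Why: I–Li exchange and transmetalation give a configurationally stable (E)-alkenyl Grignard with no residual t-BuLi, and its Cram-chelate addition (α-OPMB) sets C6 syn to C7-OPMB, i.e. the target C6 configuration; the aldehyde reacts far faster than the tiglate or the vinyl iodide.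

Step 15
Reactants: 23 (2Z,4S,5S,6R,7E)-11-[(tert-butyldimethylsilyl)oxy]-6-hydroxy-2-iodo-5-[(4-methoxybenzyl)oxy]-8-methylundeca-2,7-dien-4-yl (2E)-2-methylbut-2-enoate
Product: 24 (2Z,4S,5S,6S)-6-[(2R,3R)-3-{3-[(tert-butyldimethylsilyl)oxy]propyl}-3-methyloxiran-2-yl]-6-hydroxy-2-iodo-5-[(4-methoxybenzyl)oxy]hex-2-en-4-yl (2E)-2-methylbut-2-enoate
Conditions: mCPBA, NaHCO3, CH2Cl2, −20 → 0 °C
Reagents that add atoms: 3-chloroperoxybenzoic acid OOC(=O)c1cccc(Cl)c1
Why: Hydroxyl-directed Prilezhaev epoxidation of the only electron-rich alkene; the C15 methyl cis to C6 enforces the A(1,3)-minimised conformer (C6-H eclipsing the alkene), so oxygen is delivered syn to OH to give the threo (4R,5R) epoxide (about 95:5 expected).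

Step 16
Reactants: 25 tert-butyl 2-(diethoxyphosphoryl)acetate; 26 benzyl chloromethyl ether
Product: 27 tert-butyl 3-(benzyloxy)-2-(diethoxyphosphoryl)propanoate (racemic)
Conditions: NaH, THF, 0 °C; then 26, 0 °C → rt
Reagents that add atoms: benzyl chloromethyl ether ClCOCc1ccccc1
Why: C-alkylation of the phosphonoacetate anion introduces the future C13 as a protected hydroxymethyl group.

Step 17
Reactants: 27 tert-butyl 3-(benzyloxy)-2-(diethoxyphosphoryl)propanoate
Product: 28 tert-butyl 2-(diethoxyphosphoryl)-3-hydroxypropanoate (racemic)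
Conditions: H2 (1 atm), 10% Pd/C, EtOAc, rt
Reagents that add atoms: none
Why: Hydrogenolysis of the benzyl ether at a stage where no alkene or halide is present.

Step 18
Reactants: 28 tert-butyl 2-(diethoxyphosphoryl)-3-hydroxypropanoate
Product: 29 tert-butyl 3-[(tert-butyldiphenylsilyl)oxy]-2-(diethoxyphosphoryl)propanoate (racemic)
Conditions: TBDPSCl, imidazole, DMF, rt
Reagents that add atoms: tert-butyl(chloro)diphenylsilane CC(C)(C)[Si](Cl)(c1ccccc1)c1ccccc1
Why: Silyl protection gives a C13 group that survives every later step and comes off last under buffered fluoride.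

Step 19
Reactants: 29 tert-butyl 3-[(tert-butyldiphenylsilyl)oxy]-2-(diethoxyphosphoryl)propanoate
Product: 30 3-[(tert-butyldiphenylsilyl)oxy]-2-(diethoxyphosphoryl)propanoic acid (racemic)
Conditions: TFA/CH2Cl2 1:4, 0 °C → rt
Reagents that add atoms: none
Why: Acidolysis of the tert-butyl ester gives the acid without base, which would risk β-elimination; the primary TBDPS ether tolerates TFA.

Step 20
Reactants: 24 the epoxy alcohol from step 15; 30 3-[(tert-butyldiphenylsilyl)oxy]-2-(diethoxyphosphoryl)propanoic acid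
Product: 31 C6-O-[3-(tert-butyldiphenylsilyloxy)-2-(diethoxyphosphoryl)propanoyl] ester of 24 (4R,5R,6S,7R,8S; both epimers at the P-bearing carbon)
Conditions: DCC, DMAP (0.2 equiv), CH2Cl2, 0 °C → rt
Reagents that add atoms: acid 30 CCOP(=O)(OCC)C(CO[Si](c1ccccc1)(c1ccccc1)C(C)(C)C)C(=O)O
Why: Steglich acylation of the only free hydroxyl attaches C11–C13; the new phosphonate stereocentre is destroyed in step 23, and the C7 descriptor change is CIP-only.

Step 21
Reactants: 31 the phosphonoacetate ester from step 20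
Product: 32 C7-hydroxy compound (31 without PMB; 4R,5R,6S,7R,8S)
Conditions: DDQ, CH2Cl2/pH 7 buffer 10:1, 0 °C → rt; used directly
Reagents that add atoms: none
Why: Oxidative PMB cleavage under buffered conditions leaves the silyl ethers, epoxide, vinyl iodide and both esters intact.

Step 22
Reactants: 32 the C7 alcohol from step 21
Product: 33 C7 ketone (4R,5R,6R,8S by CIP; geometry unchanged)
Conditions: Dess–Martin periodinane, NaHCO3, CH2Cl2, 0 °C → rt
Reagents that add atoms: none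
Why: Neutral oxidation removes the relay stereocentre (C7) without epimerising C6 or C8 and before any acyl migration can occur.

Step 23
Reactants: 33 the C7 ketone from step 22
Product: 34 (1S,2Z)-1-[(2S)-2-[(2R,3R)-3-{3-[(tert-butyldimethylsilyl)oxy]propyl}-3-methyloxiran-2-yl]-4-{[(tert-butyldiphenylsilyl)oxy]methyl}-5-oxo-2,5-dihydrofuran-3-yl]-3-iodobut-2-en-1-yl (2E)-2-methylbut-2-enoate
Conditions: LiCl, i-Pr2NEt, MeCN, 0 °C → rt
Reagents that add atoms: none
Why: Intramolecular Horner–Wadsworth–Emmons olefination under Masamune–Roush conditions closes the tetrasubstituted butenolide; the weak base deprotonates only the Li-chelated phosphonate, and any β-loss of silanolate is a reversible oxa-Michael step whereas the olefination is irreversible.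

Step 24
Reactants: 34 the butenolide from step 23
Product: 35 C1 primary alcohol (34 without TBS; 3-hydroxypropyl on the oxirane)
Conditions: HF·pyridine, excess pyridine, THF, 0 °C
Reagents that add atoms: none
Why: Buffered HF·pyridine cleaves the primary alkyl TBS ether much faster than the primary TBDPS ether and is mild enough for the epoxide.

Step 25
Reactants: 35 the C1 alcohol from step 24
Product: 36 C1 aldehyde (3-oxopropyl on the oxirane)
Conditions: Dess–Martin periodinane, NaHCO3, CH2Cl2, 0 °C → rt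
Reagents that add atoms: none
Why: Neutral oxidation gives the aldehyde needed for ring closure without touching the base-sensitive butenolide.

Step 26
Reactants: 36 the iodo-aldehyde from step 25
Product: 37 13-O-TBDPS ether of the target as a mixture of C1 epimers (4R,5R,6S,8S,9Z)
Conditions: CrCl2 (10 equiv), NiCl2 (0.2 equiv), degassed DMSO, 2 mM, rt, slow addition; aq work-up
Reagents that add atoms: none
Why: Intramolecular Nozaki–Hiyama–Kishi reaction (Ni-catalysed oxidative addition to the vinyl iodide, transmetalation to Cr(III), addition to the aldehyde) closes the 10-membered ring with retention of the (Z)-alkene and tolerates esters, lactone and epoxide; the C1 ratio is not predictable, so both epimers are carried on.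

Step 27
Reactants: 37 the macrocyclic allylic alcohols from step 26
Product: 38 (4R,5R,6S,8S,9Z)-13-[(tert-butyldiphenylsilyl)oxy]-4,5-epoxy-1-oxo-8-tigloyloxygermacra-7(11),9-dien-12,6-olide
Conditions: Dess–Martin periodinane, NaHCO3, CH2Cl2, 0 °C
Reagents that add atoms: none
Why: Oxidation converges both C1 epimers onto a single enone.

Step 28
Reactants: 38 the macrocyclic enone from step 27
Product: 39 (1R,4R,5R,6S,8S,9Z)-13-[(tert-butyldiphenylsilyl)oxy]-4,5-epoxy-1-hydroxy-8-tigloyloxygermacra-7(11),9-dien-12,6-olide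
Conditions: (S)-2-methyl-CBS-oxazaborolidine (1.0 equiv), catecholborane (1.5 equiv), toluene/CH2Cl2, −78 °C; pH 7 buffer
Reagents that add atoms: none
Why: Corey–Bakshi–Shibata reduction with the α-branched alkenyl group (C10) as the large substituent gives the (1R)-alcohol by catalyst control; the esters and the tetrasubstituted butenolide are inert to catecholborane at −78 °C.

Step 29
Reactants: 39 the (1R)-alcohol from step 28
Product: 40 (1R,4R,5R,6S,8S,9Z)-4,5-epoxy-1,13-dihydroxy-8-[(2E)-2-methylbut-2-enoyloxy]germacra-7(11),9-dien-12,6-olide (CNP0167056.1)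
Conditions: TBAF/AcOH 1:1, THF, 0 °C → rt
Reagents that add atoms: none
Why: Near-neutral buffered fluoride removes the last silyl group without acid-induced transannular epoxide opening or base-induced tiglate migration or lactone opening.

## Compound list

1 | cis-1,3-O-benzylideneglycerol (cis-2-phenyl-1,3-dioxan-5-ol) | O[C@H]1CO[C@@H](c2ccccc2)OC1 | starting material
2 | cis-5-[(4-methoxybenzyl)oxy]-2-phenyl-1,3-dioxane | COc1ccc(CO[C@H]2CO[C@@H](c3ccccc3)OC2)cc1 | intermediate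
3 | 2-[(4-methoxybenzyl)oxy]propane-1,3-diol | COc1ccc(COC(CO)CO)cc1 | intermediate
4 | (S)-3-hydroxy-2-[(4-methoxybenzyl)oxy]propyl acetate | CC(=O)OC[C@@H](OCc1ccc(OC)cc1)CO | intermediate
5 | (R)-3-[(tert-butyldiphenylsilyl)oxy]-2-[(4-methoxybenzyl)oxy]propyl acetate | CC(=O)OC[C@@H](OCc1ccc(OC)cc1)CO[Si](c1ccccc1)(c1ccccc1)C(C)(C)C | intermediate
6 | (R)-3-[(tert-butyldiphenylsilyl)oxy]-2-[(4-methoxybenzyl)oxy]propan-1-ol | OC[C@@H](OCc1ccc(OC)cc1)CO[Si](c1ccccc1)(c1ccccc1)C(C)(C)C | intermediate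
7 | (S)-3-[(tert-butyldiphenylsilyl)oxy]-2-[(4-methoxybenzyl)oxy]propanal | O=C[C@@H](OCc1ccc(OC)cc1)CO[Si](c1ccccc1)(c1ccccc1)C(C)(C)C | intermediate
8 | 1-propynylmagnesium bromide | CC#C[Mg]Br | starting material
9 | (2S,3S)-1-[(tert-butyldiphenylsilyl)oxy]-2-[(4-methoxybenzyl)oxy]hex-4-yn-3-ol | CC#C[C@H](O)[C@@H](OCc1ccc(OC)cc1)CO[Si](c1ccccc1)(c1ccccc1)C(C)(C)C | intermediate
10 | cyclic sodium alkenylalanate from 9 (Al on C10 and on the C8 oxygen; not isolated) | [Na+].COCCO[Al-]1(OCCOC)O[C@H]([C@H](CO[Si](c2ccccc2)(c2ccccc2)C(C)(C)C)OCc2ccc(OC)cc2)C=C1C | intermediate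
11 | (2S,3S,4Z)-1-[(tert-butyldiphenylsilyl)oxy]-5-iodo-2-[(4-methoxybenzyl)oxy]hex-4-en-3-ol | C/C(I)=C/[C@H](O)[C@@H](OCc1ccc(OC)cc1)CO[Si](c1ccccc1)(c1ccccc1)C(C)(C)C | intermediate
12 | tiglic acid ((2E)-2-methylbut-2-enoic acid) | C/C=C(\C)C(=O)O | starting material
13 | (2S,3S,4Z)-1-[(tert-butyldiphenylsilyl)oxy]-5-iodo-2-[(4-methoxybenzyl)oxy]hex-4-en-3-yl (2E)-2-methylbut-2-enoate | C/C=C(\C)C(=O)O[C@@H](/C=C(/C)I)[C@@H](OCc1ccc(OC)cc1)CO[Si](c1ccccc1)(c1ccccc1)C(C)(C)C | intermediate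
14 | (2S,3S,4Z)-1-hydroxy-5-iodo-2-[(4-methoxybenzyl)oxy]hex-4-en-3-yl (2E)-2-methylbut-2-enoate | C/C=C(\C)C(=O)O[C@@H](/C=C(/C)I)[C@@H](OCc1ccc(OC)cc1)CO | intermediate
15 | (2R,3S,4Z)-5-iodo-2-[(4-methoxybenzyl)oxy]-1-oxohex-4-en-3-yl (2E)-2-methylbut-2-enoate | C/C=C(\C)C(=O)O[C@@H](/C=C(/C)I)[C@@H](OCc1ccc(OC)cc1)C=O | intermediate
16 | 4-pentyn-1-ol | C#CCCCO | starting material
17 | trimethylaluminium | C[Al](C)C | starting material
18 | (E)-alkenylalane from carboalumination of 16 (O-AlMe2 and C-AlMe2; not isolated) | C[Al](C)OCCC/C(C)=C/[Al](C)C | intermediate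
19 | (E)-5-iodo-4-methylpent-4-en-1-ol | OCCC/C(C)=C/I | intermediate
20 | (E)-tert-butyl[(5-iodo-4-methylpent-4-en-1-yl)oxy]dimethylsilane | CC(C)(C)[Si](C)(C)OCCC/C(C)=C/I | intermediate
21 | (E)-[5-(tert-butyldimethylsilyloxy)-2-methylpent-1-enyl]lithium (not isolated) | CC(C)(C)[Si](C)(C)OCCC/C(C)=C/[Li] | intermediate
22 | (E)-[5-(tert-butyldimethylsilyloxy)-2-methylpent-1-enyl]magnesium bromide (not isolated) | CC(C)(C)[Si](C)(C)OCCC/C(C)=C/[Mg]Br | intermediate
23 | (2Z,4S,5S,6R,7E)-11-[(tert-butyldimethylsilyl)oxy]-6-hydroxy-2-iodo-5-[(4-methoxybenzyl)oxy]-8-methylundeca-2,7-dien-4-yl (2E)-2-methylbut-2-enoate | CC(C)(C)[Si](C)(C)OCCC/C(C)=C/[C@@H](O)[C@H](OCc1ccc(OC)cc1)[C@@H](OC(=O)/C(C)=C/C)/C=C(/C)I | intermediate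
24 | (2Z,4S,5S,6S)-6-[(2R,3R)-3-{3-[(tert-butyldimethylsilyl)oxy]propyl}-3-methyloxiran-2-yl]-6-hydroxy-2-iodo-5-[(4-methoxybenzyl)oxy]hex-2-en-4-yl (2E)-2-methylbut-2-enoate | CC(C)(C)[Si](C)(C)OCCC[C@@]1(C)O[C@@H]1[C@@H](O)[C@H](OCc1ccc(OC)cc1)[C@@H](OC(=O)/C(C)=C/C)/C=C(/C)I | intermediate
25 | tert-butyl 2-(diethoxyphosphoryl)acetate | CCOP(=O)(OCC)CC(=O)OC(C)(C)C | starting material
26 | benzyl chloromethyl ether | ClCOCc1ccccc1 | starting material
27 | tert-butyl 3-(benzyloxy)-2-(diethoxyphosphoryl)propanoate (racemic) | CCOP(=O)(OCC)C(COCc1ccccc1)C(=O)OC(C)(C)C | intermediate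
28 | tert-butyl 2-(diethoxyphosphoryl)-3-hydroxypropanoate (racemic) | CCOP(=O)(OCC)C(CO)C(=O)OC(C)(C)C | intermediate
29 | tert-butyl 3-[(tert-butyldiphenylsilyl)oxy]-2-(diethoxyphosphoryl)propanoate (racemic) | CCOP(=O)(OCC)C(CO[Si](c1ccccc1)(c1ccccc1)C(C)(C)C)C(=O)OC(C)(C)C | intermediate
30 | 3-[(tert-butyldiphenylsilyl)oxy]-2-(diethoxyphosphoryl)propanoic acid (racemic) | CCOP(=O)(OCC)C(CO[Si](c1ccccc1)(c1ccccc1)C(C)(C)C)C(=O)O | intermediate
31 | C6-O-[3-(tert-butyldiphenylsilyloxy)-2-(diethoxyphosphoryl)propanoyl] ester of 24 (4R,5R,6S,7R,8S; epimers at the P-bearing carbon) | CC(C)(C)[Si](C)(C)OCCC[C@@]1(C)O[C@@H]1[C@@H](OC(=O)C(CO[Si](c1ccccc1)(c1ccccc1)C(C)(C)C)P(=O)(OCC)OCC)[C@H](OCc1ccc(OC)cc1)[C@@H](OC(=O)/C(C)=C/C)/C=C(/C)I | intermediate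
32 | C7-hydroxy compound (31 without PMB; 4R,5R,6S,7R,8S) | CC(C)(C)[Si](C)(C)OCCC[C@@]1(C)O[C@@H]1[C@@H](OC(=O)C(CO[Si](c1ccccc1)(c1ccccc1)C(C)(C)C)P(=O)(OCC)OCC)[C@H](O)[C@@H](OC(=O)/C(C)=C/C)/C=C(/C)I | intermediate
33 | C7 ketone (4R,5R,6R,8S) | CC(C)(C)[Si](C)(C)OCCC[C@@]1(C)O[C@@H]1[C@@H](OC(=O)C(CO[Si](c1ccccc1)(c1ccccc1)C(C)(C)C)P(=O)(OCC)OCC)C(=O)[C@@H](OC(=O)/C(C)=C/C)/C=C(/C)I | intermediate
34 | (1S,2Z)-1-[(2S)-2-[(2R,3R)-3-{3-[(tert-butyldimethylsilyl)oxy]propyl}-3-methyloxiran-2-yl]-4-{[(tert-butyldiphenylsilyl)oxy]methyl}-5-oxo-2,5-dihydrofuran-3-yl]-3-iodobut-2-en-1-yl (2E)-2-methylbut-2-enoate | CC(C)(C)[Si](C)(C)OCCC[C@@]1(C)O[C@@H]1[C@H]1OC(=O)C(CO[Si](c2ccccc2)(c2ccccc2)C(C)(C)C)=C1[C@@H](OC(=O)/C(C)=C/C)/C=C(/C)I | intermediate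
35 | C1 alcohol (34 with 3-hydroxypropyl in place of 3-silyloxypropyl) | OCCC[C@@]1(C)O[C@@H]1[C@H]1OC(=O)C(CO[Si](c2ccccc2)(c2ccccc2)C(C)(C)C)=C1[C@@H](OC(=O)/C(C)=C/C)/C=C(/C)I | intermediate
36 | C1 aldehyde (3-oxopropyl on the oxirane) | O=CCC[C@@]1(C)O[C@@H]1[C@H]1OC(=O)C(CO[Si](c2ccccc2)(c2ccccc2)C(C)(C)C)=C1[C@@H](OC(=O)/C(C)=C/C)/C=C(/C)I | intermediate
37 | 13-O-TBDPS ether of the target as a C1-epimer mixture (4R,5R,6S,8S,9Z) | C/C=C(\C)C(=O)O[C@H]1/C=C(/C)C(O)CC[C@@]2(C)O[C@@H]2[C@H]2OC(=O)C(CO[Si](c3ccccc3)(c3ccccc3)C(C)(C)C)=C12 | intermediate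
38 | (4R,5R,6S,8S,9Z)-13-[(tert-butyldiphenylsilyl)oxy]-4,5-epoxy-1-oxo-8-tigloyloxygermacra-7(11),9-dien-12,6-olide | C/C=C(\C)C(=O)O[C@H]1/C=C(/C)C(=O)CC[C@@]2(C)O[C@@H]2[C@H]2OC(=O)C(CO[Si](c3ccccc3)(c3ccccc3)C(C)(C)C)=C12 | intermediate
39 | (1R,4R,5R,6S,8S,9Z)-13-[(tert-butyldiphenylsilyl)oxy]-4,5-epoxy-1-hydroxy-8-tigloyloxygermacra-7(11),9-dien-12,6-olide | C/C=C(\C)C(=O)O[C@H]1/C=C(/C)[C@H](O)CC[C@@]2(C)O[C@@H]2[C@H]2OC(=O)C(CO[Si](c3ccccc3)(c3ccccc3)C(C)(C)C)=C12 | intermediate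
40 | (1R,4R,5R,6S,8S,9Z)-4,5-epoxy-1,13-dihydroxy-8-[(2E)-2-methylbut-2-enoyloxy]germacra-7(11),9-dien-12,6-olide (CNP0167056.1) | C/C=C(\C)C(=O)O[C@H]1/C=C(/C)[C@H](O)CC[C@@]2(C)O[C@@H]2[C@H]2OC(=O)C(CO)=C12 | target

## Step count and risks

Total step count: 29 (main line 23; alkenyl iodide branch 2; phosphonate acid branch 4).
Longest linear sequence: 23 steps (steps 1–11, 14, 15, 20–29).

Three steps most likely to fail:

**Step 23 (intramolecular HWE to the tetrasubstituted butenolide).** The risks are loss of silanolate from the β-silyloxy phosphonate anion, epimerisation at C6/C8 and base opening of the β,γ-epoxy ketone. The fallback forms the C7=C11 bond by olefin metathesis instead; it sets out from 24 and returns at 34. Commercial ethyl 2-(hydroxymethyl)acrylate is silylated (TBDPSCl, imidazole) to ethyl 2-{[(tert-butyldiphenylsilyl)oxy]methyl}acrylate F1 and saponified (LiOH, THF/H2O) to 2-{[(tert-butyldiphenylsilyl)oxy]methyl}acrylic acid F2. Steglich esterification of 24 with F2 gives the C6 acrylate ester F3. DDQ then gives the C7 alcohol F4 and Dess–Martin oxidation the C7 ketone F5. Non-basic Petasis methylenation (Cp2TiMe2, toluene, 65 °C; ketone reacts before esters) gives the C7-methylene compound F6. Ring-closing metathesis (Stewart–Grubbs or Hoveyda–Grubbs II catalyst, toluene, 80 °C, ethene lost) then closes butenolide 34.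

**Step 26 (NHK closure of the 10-membered ring).** The rigid butenolide may disfavour the cyclisation conformer. The fallback changes the ring order (carbocycle before butenolide); it sets out from 31 and returns at 38. HF·pyridine/pyridine removes the TBS group of 31 to give the C1 alcohol F7, and Dess–Martin oxidation gives the C1 aldehyde F8. NHK cyclisation of this more flexible sp3-C7 substrate gives the macrocyclic C1-epimeric alcohol F9, which still carries the C7-OPMB group and the C6 phosphonoacetate. DDQ gives the 1,7-diol F10, and excess Dess–Martin periodinane gives the 1,7-diketone F11. The LiCl/i-Pr2NEt HWE then builds the butenolide on the preformed ring and delivers enone 38.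

**Step 28 (CBS reduction of the macrocyclic enone).** Ring conformation may override catalyst control at C1. The fallback inverts the wrong epimer by SN2 instead; it sets out from 37 and returns at 39. The C1 epimers of 37 are separated by chromatography; the (1R)-epimer is 39 itself. The (1S)-alcohol F12 is inverted by Mitsunobu reaction with chloroacetic acid (PPh3, DIAD, toluene, 0 °C) to the (1R)-chloroacetate F13, which is cleaved with thiourea/NaHCO3 in EtOH (neutral, leaves tiglate and lactone intact) to give 39.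

## Further compounds

F1 | step 23 | ethyl 2-{[(tert-butyldiphenylsilyl)oxy]methyl}acrylate | C=C(CO[Si](c1ccccc1)(c1ccccc1)C(C)(C)C)C(=O)OCC
F2 | step 23 | 2-{[(tert-butyldiphenylsilyl)oxy]methyl}acrylic acid | C=C(CO[Si](c1ccccc1)(c1ccccc1)C(C)(C)C)C(=O)O
F3 | step 23 | C6-O-[2-(tert-butyldiphenylsilyloxymethyl)acryloyl] ester of 24 | CC(C)(C)[Si](C)(C)OCCC[C@@]1(C)O[C@@H]1[C@@H](OC(=O)C(=C)CO[Si](c1ccccc1)(c1ccccc1)C(C)(C)C)[C@H](OCc1ccc(OC)cc1)[C@@H](OC(=O)/C(C)=C/C)/C=C(/C)I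
F4 | step 23 | C7 alcohol from F3 (PMB removed) | CC(C)(C)[Si](C)(C)OCCC[C@@]1(C)O[C@@H]1[C@@H](OC(=O)C(=C)CO[Si](c1ccccc1)(c1ccccc1)C(C)(C)C)[C@H](O)[C@@H](OC(=O)/C(C)=C/C)/C=C(/C)I
F5 | step 23 | C7 ketone from F4 | CC(C)(C)[Si](C)(C)OCCC[C@@]1(C)O[C@@H]1[C@@H](OC(=O)C(=C)CO[Si](c1ccccc1)(c1ccccc1)C(C)(C)C)C(=O)[C@@H](OC(=O)/C(C)=C/C)/C=C(/C)I
F6 | step 23 | C7-methylene compound from F5 (metathesis precursor) | CC(C)(C)[Si](C)(C)OCCC[C@@]1(C)O[C@@H]1[C@@H](OC(=O)C(=C)CO[Si](c1ccccc1)(c1ccccc1)C(C)(C)C)C(=C)[C@@H](OC(=O)/C(C)=C/C)/C=C(/C)I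
F7 | step 26 | C1 alcohol from 31 (TBS removed) | OCCC[C@@]1(C)O[C@@H]1[C@@H](OC(=O)C(CO[Si](c1ccccc1)(c1ccccc1)C(C)(C)C)P(=O)(OCC)OCC)[C@H](OCc1ccc(OC)cc1)[C@@H](OC(=O)/C(C)=C/C)/C=C(/C)I
F8 | step 26 | C1 aldehyde from F7 | O=CCC[C@@]1(C)O[C@@H]1[C@@H](OC(=O)C(CO[Si](c1ccccc1)(c1ccccc1)C(C)(C)C)P(=O)(OCC)OCC)[C@H](OCc1ccc(OC)cc1)[C@@H](OC(=O)/C(C)=C/C)/C=C(/C)I
F9 | step 26 | macrocyclic C1-epimeric alcohol with C7-OPMB and C6 phosphonoacetate | C/C=C(\C)C(=O)O[C@H]1/C=C(/C)C(O)CC[C@@]2(C)O[C@@H]2[C@@H](OC(=O)C(CO[Si](c2ccccc2)(c2ccccc2)C(C)(C)C)P(=O)(OCC)OCC)[C@@H]1OCc1ccc(OC)cc1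
F10 | step 26 | macrocyclic 1,7-diol from F9 | C/C=C(\C)C(=O)O[C@H]1/C=C(/C)C(O)CC[C@@]2(C)O[C@@H]2[C@@H](OC(=O)C(CO[Si](c2ccccc2)(c2ccccc2)C(C)(C)C)P(=O)(OCC)OCC)[C@@H]1O
F11 | step 26 | macrocyclic 1,7-diketone from F10 | C/C=C(\C)C(=O)O[C@H]1/C=C(/C)C(=O)CC[C@@]2(C)O[C@@H]2[C@@H](OC(=O)C(CO[Si](c2ccccc2)(c2ccccc2)C(C)(C)C)P(=O)(OCC)OCC)C1=O
F12 | step 28 | (1S)-epimer of 39 | C/C=C(\C)C(=O)O[C@H]1/C=C(/C)[C@@H](O)CC[C@@]2(C)O[C@@H]2[C@H]2OC(=O)C(CO[Si](c3ccccc3)(c3ccccc3)C(C)(C)C)=C12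
F13 | step 28 | (1R)-1-O-chloroacetate of 39 | C/C=C(\C)C(=O)O[C@H]1/C=C(/C)[C@H](OC(=O)CCl)CC[C@@]2(C)O[C@@H]2[C@H]2OC(=O)C(CO[Si](c3ccccc3)(c3ccccc3)C(C)(C)C)=C12
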